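**Retrosynthetic overview**
1. Target 10 ⇒ 8 by a last-step, peri-chelation-controlled 5-O-demethylation. No protecting group is used anywhere.
2. 8 ⇒ C2–C1' bond. Chromone 5 serves as its C2 carbanion, an α-lithiated cyclic enol ether, i.e. the masked acyl anion of the aroylacetaldehyde. C2 is natively electrophilic, and it attacks a carbonyl carbon of the C2-symmetric quinone 2, which is also electrophilic.
3. The p-quinol adduct is reductively re-aromatised in the same flask. The untouched quinone C=O becomes the free 4'-OH.
4. 5 ⇒ acetophenone 3 plus one carbon from DMF-DMA. 2 ⇒ 2,3-dimethoxyphenol 1 by para-oxidation.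
5. Ring order: A is bought intact, C is closed in step 2, and B is joined dearomatised and then aromatised in step 3.

Assumption: the target has no stereocentre and no hindered axis, so it is achiral and there is no enantiomer to select; 1 and 3 are taken as catalogue compounds.

**Route**

Step 1
Reactants: 1 2,3-dimethoxyphenol
Product: 2 2,3-dimethoxy-1,4-benzoquinone
Conditions: (KSO3)2NO (2.5 equiv), KH2PO4, H2O/acetone, 0 → 23 °C
Reagents that add atoms: potassium nitrosodisulfonate (Fremy's salt), [K+].[K+].[O-]S(=O)(=O)N([O])S(=O)(=O)[O-]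
Why: Teuber oxidation, in which the first equivalent of the nitroxyl radical makes the phenoxyl radical, the second traps it at the free OMe-activated para carbon, and collapse of that adduct gives the p-quinone with little o-quinone or C–C dimer.

Step 2
Reactants: 3 1-(2-hydroxy-3,4,6-trimethoxyphenyl)ethan-1-one
Product: 5 5,7,8-trimethoxy-4H-chromen-4-one, via enaminone 4 (not isolated)
Conditions: DMF-DMA (3 equiv), toluene, 110 °C; evaporate; conc. HCl, CH2Cl2, 40 °C
Reagents that add atoms: N,N-dimethylformamide dimethyl acetal (DMF-DMA), COC(OC)N(C)C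
Why: Enaminone condensation of the methyl ketone with the amide acetal, followed by acid-induced addition–elimination of the only free OH on the β-carbon (loss of Me2NH), is the standard synthesis of 2,3-unsubstituted chromones and fixes the 5,7,8-pattern without regiochemical ambiguity.

Step 3
Reactants: 5 5,7,8-trimethoxy-4H-chromen-4-one, 2 2,3-dimethoxy-1,4-benzoquinone
Product: 8 4'-hydroxy-5,7,8,2',3'-pentamethoxyflavone, via 2-lithiochromone 6 (not isolated), via racemic p-quinol 7 (not isolated)
Conditions: TMPH, n-BuLi, THF, −78 °C; add 5 dropwise, 20 min; cannulate into 2 (1.5 equiv), THF, −78 °C, 1 h; then AcOH (10 equiv), Zn dust (5 equiv), −78 → 23 °C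
Reagents that add atoms: none
Why: Proposed new method: C2–H is the most acidic C–H of a 4-pyranone (TMP–zinc bases metalate chromones there, lithium amides lithiate 4-quinolones and 4-pyridones there, and the 5-OMe/C4=O chelate holds Li away from C3–H), so LiTMP gives the α-lithiated enol ether 6 as a masked acyl anion, which as a hard organolithium adds 1,2 to a carbonyl of 2 (both are equivalent, so only one quinol can form, and its single stereocentre is racemic and erased at once), and Zn/AcOH then expels the tertiary OH in a two-electron reductive aromatisation to the para-phenol, the closest known reaction type being aryl- or vinyllithium 1,2-addition to p-benzoquinones or quinone monoketals followed by reductive aromatisation of the p-quinol.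

Step 4
Reactants: 8 4'-hydroxy-5,7,8,2',3'-pentamethoxyflavone
Product: 10 5,4'-dihydroxy-7,8,2',3'-tetramethoxyflavone, via bis(dichloroboryl) ether 9 (not isolated)
Conditions: BCl3 (3 equiv), CH2Cl2, −78 → 0 °C; then H2O/MeOH
Reagents that add atoms: none
Why: Chelation-controlled Lewis-acid ether cleavage, in which BCl3 bound to C4=O reaches only the peri 5-OMe through a six-membered chelate and chloride removes its methyl below 0 °C, while the unchelated 7-, 8-, 2'- and 3'-OMe groups survive and the 4'-O–BCl2 ester is hydrolysed back to OH on work-up.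

**Compound list**
1 | 2,3-dimethoxyphenol | COc1cccc(O)c1OC | starting material
2 | 2,3-dimethoxy-1,4-benzoquinone | COC1=C(OC)C(=O)C=CC1=O | intermediate
3 | 1-(2-hydroxy-3,4,6-trimethoxyphenyl)ethan-1-one | CC(=O)c1c(O)c(OC)c(OC)cc1OC | starting material
4 | (E)-3-(dimethylamino)-1-(2-hydroxy-3,4,6-trimethoxyphenyl)prop-2-en-1-one | CN(C)/C=C/C(=O)c1c(O)c(OC)c(OC)cc1OC | intermediate
5 | 5,7,8-trimethoxy-4H-chromen-4-one | COc1cc(OC)c2c(=O)ccoc2c1OC | intermediate
6 | 2-lithio-5,7,8-trimethoxy-4H-chromen-4-one | [Li]c1cc(=O)c2c(OC)cc(OC)c(OC)c2o1 | intermediate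
7 | (±)-4-hydroxy-2,3-dimethoxy-4-(5,7,8-trimethoxy-4-oxo-4H-chromen-2-yl)cyclohexa-2,5-dien-1-one (formed as its lithium alkoxide, protonated by AcOH) | COC1=C(OC)C(O)(C=CC1=O)c1cc(=O)c2c(OC)cc(OC)c(OC)c2o1 | intermediate
8 | 4'-hydroxy-5,7,8,2',3'-pentamethoxyflavone | COc1cc(OC)c2c(=O)cc(-c3ccc(O)c(OC)c3OC)oc2c1OC | intermediate
9 | 5,4'-bis(dichloroboryloxy)-7,8,2',3'-tetramethoxyflavone (5-O–B chelated to C4=O) | COc1cc(OB(Cl)Cl)c2c(=O)cc(-c3ccc(OB(Cl)Cl)c(OC)c3OC)oc2c1OC | intermediate
10 | 5,4'-dihydroxy-7,8,2',3'-tetramethoxyflavone (achiral) | COc1cc(O)c2c(=O)cc(-c3ccc(O)c(OC)c3OC)oc2c1OC | target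

**Totals**
Total steps: 4. Longest linear sequence: 3 (3 → 5 → 8 → 10; the branch 1 → 2 joins at step 3).

**Three steps most likely to fail**

Step 3 carries four risks:
- competing C3 or C6 lithiation
- attack of 6 on unlithiated 5
- electron transfer to the quinone
- 1,4-addition

The fallback sets out from 5, with 1 supplying the aryl partner, and comes back at 8. It keeps the same C2 carbanion but makes it a soft zinc species, and it changes the B-ring electrophile from a quinone carbonyl to an aryl halide. Compound 1 is para-brominated with Bu4NBr3 in CH2Cl2/MeOH to 4-bromo-2,3-dimethoxyphenol F1. Compound 5 is zincated at C2 with TMPZnCl·LiCl in THF at 25 °C to (5,7,8-trimethoxy-4-oxo-4H-chromen-2-yl)zinc chloride F2. A Pd(OAc)2/SPhos Negishi coupling, with slow addition of the zinc reagent so that the free OH is tolerated, then gives 8.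

Step 4 could lose the neighbouring 3'-OMe with help from the 4'-O–boron ester, or lose the 8-OMe. The fallback sets out from 8 and comes back at 10. The 4'-OH is first masked with Ac2O/pyridine to give 4'-acetoxy-5,7,8,2',3'-pentamethoxyflavone F3. With no boron held next to the 3'-OMe, BCl3 at −78 → 0 °C removes only the 5-methyl and gives 4'-acetoxy-5-hydroxy-7,8,2',3'-tetramethoxyflavone F4. K2CO3/MeOH at 23 °C then frees the phenol.

Step 1 could give o-quinone, dimers, or hydrolysis of the methoxyquinone in water. The fallback sets out from 1 and comes back at 2. It installs the para oxygen by ionic rather than radical chemistry. Elbs persulfate oxidation (K2S2O8, aq KOH, 10 °C) gives potassium 4-hydroxy-2,3-dimethoxyphenyl sulfate F5. Warm dilute HCl hydrolyses it to 2,3-dimethoxybenzene-1,4-diol F6, and Ag2O in Et2O over Na2SO4 oxidises that under anhydrous conditions to 2.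

**Further compounds**
F1 | step 3 | 4-bromo-2,3-dimethoxyphenol | COc1c(O)ccc(Br)c1OC
F2 | step 3 | (5,7,8-trimethoxy-4-oxo-4H-chromen-2-yl)zinc chloride | Cl[Zn]c1cc(=O)c2c(OC)cc(OC)c(OC)c2o1
F3 | step 4 | 4'-acetoxy-5,7,8,2',3'-pentamethoxyflavone | COc1cc(OC)c2c(=O)cc(-c3ccc(OC(C)=O)c(OC)c3OC)oc2c1OC
F4 | step 4 | 4'-acetoxy-5-hydroxy-7,8,2',3'-tetramethoxyflavone | COc1cc(O)c2c(=O)cc(-c3ccc(OC(C)=O)c(OC)c3OC)oc2c1OC
F5 | step 1 | potassium 4-hydroxy-2,3-dimethoxyphenyl sulfate | [K+].COc1c(O)ccc(OS(=O)(=O)[O-])c1OC
F6 | step 1 | 2,3-dimethoxybenzene-1,4-diol | COc1c(O)ccc(O)c1OC
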